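**Retrosynthetic overview**
1. Target 24 ⇐ tetrabenzyl biflavone 23 by hydrogenolysis of four benzyl ethers; the two methyl ethers stay.
2. 23 ⇐ 2'-hydroxychalcone 21 (I2/DMSO closure; ring C of unit B is formed last) ⇐ key Claisen–Schmidt aldol condensation of the biaryl methyl ketone 18 with aldehyde 19 (C2''–C3'' bond).
3. 18 ⇐ 6-iodoflavone 10 + aryl boronate 16 by Suzuki–Miyaura coupling (C6–C8'' biaryl bond), then MOM removal.
4. 10 ⇐ acetophenone 2 + aldehyde 3 by the same aldol/oxidative-cyclisation pair (ring C of unit A is formed first), then 5-O-debenzylation, C6 iodination and re-benzylation.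
5. 16 ⇐ 2',6'-dihydroxy-4'-methoxyacetophenone 11 by mono-benzylation, ortho-iodination, MOM protection and Miyaura borylation.

Assumption: the SMILES has no stereodescriptor (no stereocentre; the hindered 6,8''-biaryl axis is undefined), so the axis is formed without control and the product is racemic at the axis if it is configurationally stable.
Naming: unit A is the 6-linked 4'-methoxyflavone; unit B is the 8''-linked 7''-methoxyflavone.

**Route**

Step 1
Reactants: 1 2',4',6'-trihydroxyacetophenone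
Product: 2 1-[2,4-bis(benzyloxy)-6-hydroxyphenyl]ethanone
Conditions: BnBr (2.1 equiv), K2CO3 (2.5 equiv), DMF, 0 °C to rt, 16 h
Reagents that add atoms: benzyl bromide, BrCc1ccccc1
Why: Williamson etherification; after the 4-OH and one ortho-OH are alkylated, the last ortho-OH is locked in a hydrogen bond to the ketone and is not benzylated.

Step 2
Reactants: 2 1-[2,4-bis(benzyloxy)-6-hydroxyphenyl]ethanone; 3 4-methoxybenzaldehyde
Product: 5 (E)-1-[2,4-bis(benzyloxy)-6-hydroxyphenyl]-3-(4-methoxyphenyl)prop-2-en-1-one, via β-hydroxy ketone 4 (not isolated)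
Conditions: KOH (50% aq., 10 equiv), EtOH, rt, 36 h
Reagents that add atoms: none
Why: Claisen–Schmidt crossed aldol condensation; only the methyl ketone enolises, only the aldehyde is a good acceptor, and E1cB loss of water from racemic aldol 4 gives the conjugated (E)-enone under thermodynamic control.

Step 3
Reactants: 5 (E)-1-[2,4-bis(benzyloxy)-6-hydroxyphenyl]-3-(4-methoxyphenyl)prop-2-en-1-one
Product: 7 5,7-bis(benzyloxy)-2-(4-methoxyphenyl)-4H-chromen-4-one, via flavanone 6 (not isolated)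
Conditions: I2 (10 mol%), DMSO, 130 °C, 3 h
Reagents that add atoms: none
Why: iodine-catalysed oxidative cyclisation of a 2'-hydroxychalcone; oxa-Michael closure to the racemic flavanone and dehydrogenation with DMSO as terminal oxidant give the flavone, and benzyl ethers tolerate the conditions.

Step 4
Reactants: 7 5,7-bis(benzyloxy)-2-(4-methoxyphenyl)-4H-chromen-4-one
Product: 8 7-(benzyloxy)-5-hydroxy-2-(4-methoxyphenyl)-4H-chromen-4-one
Conditions: MgBr2·OEt2 (3 equiv), toluene/Et2O, 80 °C, 8 h; aq. HCl work-up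
Reagents that add atoms: none
Why: chelation-controlled selective debenzylation; Mg bridges the C4 carbonyl and the peri 5-oxygen, so bromide removes only that benzyl group (SN2 at the benzylic carbon) and the 7-benzyl ether stays.

Step 5
Reactants: 8 7-(benzyloxy)-5-hydroxy-2-(4-methoxyphenyl)-4H-chromen-4-one
Product: 9 7-(benzyloxy)-5-hydroxy-6-iodo-2-(4-methoxyphenyl)-4H-chromen-4-one
Conditions: BnMe3N·ICl2 (1.2 equiv), CaCO3 (1.5 equiv), CH2Cl2/MeOH (5:2), rt, 16 h
Reagents that add atoms: benzyltrimethylammonium dichloroiodate, C[N+](C)(C)Cc1ccccc1.Cl[I-]Cl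
Why: electrophilic aromatic iodination directed by the chelated 5-OH; bond fixation in the hydrogen-bonded hydroxy ketone makes C6 (ortho to 5-OH) the reactive site of 5-hydroxy-7-alkoxyflavones, so C8 and the anisyl ring are left alone.

Step 6
Reactants: 9 7-(benzyloxy)-5-hydroxy-6-iodo-2-(4-methoxyphenyl)-4H-chromen-4-one
Product: 10 5,7-bis(benzyloxy)-6-iodo-2-(4-methoxyphenyl)-4H-chromen-4-one
Conditions: BnBr (1.5 equiv), K2CO3 (3 equiv), DMF, 60 °C, 12 h
Reagents that add atoms: benzyl bromide, BrCc1ccccc1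
Why: Williamson etherification of the chelated 5-OH under forcing conditions masks the phenol next to the C–I bond before the palladium step.

Step 7
Reactants: 11 2',6'-dihydroxy-4'-methoxyacetophenone
Product: 12 1-[2-(benzyloxy)-6-hydroxy-4-methoxyphenyl]ethanone
Conditions: BnBr (1.05 equiv), K2CO3 (1.2 equiv), acetone, reflux, 6 h
Reagents that add atoms: benzyl bromide, BrCc1ccccc1
Why: Williamson mono-etherification; the two OH groups of symmetric 11 are equivalent, and after the first benzylation the remaining OH is held in the hydrogen bond to the ketone, which stops the reaction at the monoether.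

Step 8
Reactants: 12 1-[2-(benzyloxy)-6-hydroxy-4-methoxyphenyl]ethanone
Product: 13 1-[6-(benzyloxy)-2-hydroxy-3-iodo-4-methoxyphenyl]ethanone
Conditions: BnMe3N·ICl2 (1.05 equiv), NaHCO3 (2 equiv), CH2Cl2/MeOH (5:2), rt, 6 h
Reagents that add atoms: benzyltrimethylammonium dichloroiodate, C[N+](C)(C)Cc1ccccc1.Cl[I-]Cl
Why: electrophilic aromatic iodination ortho to the chelated phenol (same bond-fixation control as in step 5) places iodine between OH and OMe, the carbon that becomes C8'' of unit B.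

Step 9
Reactants: 13 1-[6-(benzyloxy)-2-hydroxy-3-iodo-4-methoxyphenyl]ethanone
Product: 15 1-[6-(benzyloxy)-3-iodo-4-methoxy-2-(methoxymethoxy)phenyl]ethanone, via sodium phenoxide 14 (not isolated)
Conditions: NaH (1.1 equiv), DMF, 0 °C, 30 min; then MOMCl (1.3 equiv), 0 °C to rt
Reagents that add atoms: chloromethyl methyl ether, COCCl
Why: O-alkylation (Williamson type) of the preformed phenoxide with MOMCl gives an acetal that survives base and palladium and is later removed by mild acid without touching benzyl ethers.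

Step 10
Reactants: 15 1-[6-(benzyloxy)-3-iodo-4-methoxy-2-(methoxymethoxy)phenyl]ethanone
Product: 16 1-[6-(benzyloxy)-4-methoxy-2-(methoxymethoxy)-3-(4,4,5,5-tetramethyl-1,3,2-dioxaborolan-2-yl)phenyl]ethanone
Conditions: B2pin2 (1.5 equiv), Pd(dppf)Cl2 (5 mol%), KOAc (3 equiv), 1,4-dioxane, 90 °C, 16 h
Reagents that add atoms: bis(pinacolato)diboron, CC1(C)OB(OC1(C)C)B1OC(C)(C)C(C)(C)O1
Why: Miyaura borylation (oxidative addition of the aryl iodide to zerovalent palladium, acetate-assisted transmetalation with B2pin2, reductive elimination); KOAc is too weak to enolise the ketone or to trigger Suzuki homocoupling.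

Step 11
Reactants: 10 5,7-bis(benzyloxy)-6-iodo-2-(4-methoxyphenyl)-4H-chromen-4-one; 16 1-[6-(benzyloxy)-4-methoxy-2-(methoxymethoxy)-3-(4,4,5,5-tetramethyl-1,3,2-dioxaborolan-2-yl)phenyl]ethanone
Product: 17 6-[3-acetyl-4-(benzyloxy)-6-methoxy-2-(methoxymethoxy)phenyl]-5,7-bis(benzyloxy)-2-(4-methoxyphenyl)-4H-chromen-4-one
Conditions: 16 (1.8 equiv), Pd(OAc)2 (10 mol%), SPhos (20 mol%), K3PO4 (3 equiv), toluene/H2O (10:1), 100 °C, 18 h
Reagents that add atoms: none
Why: Suzuki–Miyaura cross-coupling with the bulky electron-rich SPhos ligand, which is suited to tetra-ortho-substituted biaryls; excess boronate offsets protodeboronation, and the new biaryl axis forms without stereocontrol (racemic).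

Step 12
Reactants: 17 6-[3-acetyl-4-(benzyloxy)-6-methoxy-2-(methoxymethoxy)phenyl]-5,7-bis(benzyloxy)-2-(4-methoxyphenyl)-4H-chromen-4-one
Product: 18 6-[3-acetyl-4-(benzyloxy)-2-hydroxy-6-methoxyphenyl]-5,7-bis(benzyloxy)-2-(4-methoxyphenyl)-4H-chromen-4-one
Conditions: 3 M aq. HCl, MeOH/THF (1:1), 50 °C, 3 h
Reagents that add atoms: none
Why: acid-catalysed acetal (MOM) cleavage frees only the phenol ortho to the acetyl group; benzyl and methyl ethers and the flavone are stable to dilute HCl in methanol.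

Step 13
Reactants: 18 6-[3-acetyl-4-(benzyloxy)-2-hydroxy-6-methoxyphenyl]-5,7-bis(benzyloxy)-2-(4-methoxyphenyl)-4H-chromen-4-one; 19 4-(benzyloxy)benzaldehyde
Product: 21 5,7-bis(benzyloxy)-6-{4-(benzyloxy)-3-[(E)-3-(4-(benzyloxy)phenyl)prop-2-enoyl]-2-hydroxy-6-methoxyphenyl}-2-(4-methoxyphenyl)-4H-chromen-4-one, via β-hydroxy ketone 20 (not isolated)
Conditions: 19 (1.5 equiv), KOH (50% aq., 15 equiv), EtOH/THF (2:1), rt, 48 h
Reagents that add atoms: none
Why: key Claisen–Schmidt crossed aldol condensation joining the biaryl methyl ketone to the ring B aldehyde; 18 is the only enolisable partner, 19 the only good acceptor, E1cB dehydration of aldol 20 gives the (E)-chalcone, and the flavone of unit A should tolerate ethanolic KOH at room temperature.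

Step 14
Reactants: 21 5,7-bis(benzyloxy)-6-{4-(benzyloxy)-3-[(E)-3-(4-(benzyloxy)phenyl)prop-2-enoyl]-2-hydroxy-6-methoxyphenyl}-2-(4-methoxyphenyl)-4H-chromen-4-one
Product: 23 5,7-bis(benzyloxy)-6-{5-(benzyloxy)-2-[4-(benzyloxy)phenyl]-7-methoxy-4-oxo-4H-chromen-8-yl}-2-(4-methoxyphenyl)-4H-chromen-4-one, via flavanone 22 (not isolated)
Conditions: I2 (10 mol%), DMSO, 130 °C, 4 h
Reagents that add atoms: none
Why: iodine-catalysed oxidative cyclisation as in step 3; only the free 2'-OH next to the biaryl carbon can close, which fixes the 8''-linkage of unit B.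

Step 15
Reactants: 23 5,7-bis(benzyloxy)-6-{5-(benzyloxy)-2-[4-(benzyloxy)phenyl]-7-methoxy-4-oxo-4H-chromen-8-yl}-2-(4-methoxyphenyl)-4H-chromen-4-one
Product: 24 5,7-dihydroxy-6-[5-hydroxy-2-(4-hydroxyphenyl)-7-methoxy-4-oxo-4H-chromen-8-yl]-2-(4-methoxyphenyl)-4H-chromen-4-one
Conditions: H2 (1 atm), 10% Pd/C, THF/MeOH (1:1), rt, 12 h
Reagents that add atoms: none
Why: catalytic hydrogenolysis of the four aryl benzyl ethers; methyl ethers and the chromone C2–C3 double bonds are inert at 1 atm and room temperature, and no stereocentre is created.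

**Compound list**
1 | 2',4',6'-trihydroxyacetophenone | CC(=O)c1c(O)cc(O)cc1O | starting material
2 | 1-[2,4-bis(benzyloxy)-6-hydroxyphenyl]ethanone | CC(=O)c1c(O)cc(OCc2ccccc2)cc1OCc1ccccc1 | intermediate
3 | 4-methoxybenzaldehyde | COc1ccc(C=O)cc1 | starting material
4 | 1-[2,4-bis(benzyloxy)-6-hydroxyphenyl]-3-hydroxy-3-(4-methoxyphenyl)propan-1-one (racemic) | COc1ccc(C(O)CC(=O)c2c(O)cc(OCc3ccccc3)cc2OCc2ccccc2)cc1 | intermediate (not isolated)
5 | (E)-1-[2,4-bis(benzyloxy)-6-hydroxyphenyl]-3-(4-methoxyphenyl)prop-2-en-1-one | COc1ccc(/C=C/C(=O)c2c(O)cc(OCc3ccccc3)cc2OCc2ccccc2)cc1 | intermediate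
6 | 5,7-bis(benzyloxy)-2-(4-methoxyphenyl)chroman-4-one (racemic) | COc1ccc(C2CC(=O)c3c(OCc4ccccc4)cc(OCc4ccccc4)cc3O2)cc1 | intermediate (not isolated)
7 | 5,7-bis(benzyloxy)-2-(4-methoxyphenyl)-4H-chromen-4-one | COc1ccc(-c2cc(=O)c3c(OCc4ccccc4)cc(OCc4ccccc4)cc3o2)cc1 | intermediate
8 | 7-(benzyloxy)-5-hydroxy-2-(4-methoxyphenyl)-4H-chromen-4-one | COc1ccc(-c2cc(=O)c3c(O)cc(OCc4ccccc4)cc3o2)cc1 | intermediate
9 | 7-(benzyloxy)-5-hydroxy-6-iodo-2-(4-methoxyphenyl)-4H-chromen-4-one | COc1ccc(-c2cc(=O)c3c(O)c(I)c(OCc4ccccc4)cc3o2)cc1 | intermediate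
10 | 5,7-bis(benzyloxy)-6-iodo-2-(4-methoxyphenyl)-4H-chromen-4-one | COc1ccc(-c2cc(=O)c3c(OCc4ccccc4)c(I)c(OCc4ccccc4)cc3o2)cc1 | intermediate
11 | 2',6'-dihydroxy-4'-methoxyacetophenone | COc1cc(O)c(C(C)=O)c(O)c1 | starting material
12 | 1-[2-(benzyloxy)-6-hydroxy-4-methoxyphenyl]ethanone | COc1cc(O)c(C(C)=O)c(OCc2ccccc2)c1 | intermediate
13 | 1-[6-(benzyloxy)-2-hydroxy-3-iodo-4-methoxyphenyl]ethanone | COc1cc(OCc2ccccc2)c(C(C)=O)c(O)c1I | intermediate
14 | sodium 2-acetyl-3-(benzyloxy)-6-iodo-5-methoxyphenolate | [Na+].COc1cc(OCc2ccccc2)c(C(C)=O)c([O-])c1I | intermediate (not isolated)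
15 | 1-[6-(benzyloxy)-3-iodo-4-methoxy-2-(methoxymethoxy)phenyl]ethanone | COCOc1c(I)c(OC)cc(OCc2ccccc2)c1C(C)=O | intermediate
16 | 1-[6-(benzyloxy)-4-methoxy-2-(methoxymethoxy)-3-(4,4,5,5-tetramethyl-1,3,2-dioxaborolan-2-yl)phenyl]ethanone | COCOc1c(B2OC(C)(C)C(C)(C)O2)c(OC)cc(OCc2ccccc2)c1C(C)=O | intermediate
17 | 6-[3-acetyl-4-(benzyloxy)-6-methoxy-2-(methoxymethoxy)phenyl]-5,7-bis(benzyloxy)-2-(4-methoxyphenyl)-4H-chromen-4-one (racemic axis) | COc1ccc(-c2cc(=O)c3c(OCc4ccccc4)c(-c4c(OC)cc(OCc5ccccc5)c(C(C)=O)c4OCOC)c(OCc4ccccc4)cc3o2)cc1 | intermediate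
18 | 6-[3-acetyl-4-(benzyloxy)-2-hydroxy-6-methoxyphenyl]-5,7-bis(benzyloxy)-2-(4-methoxyphenyl)-4H-chromen-4-one (racemic axis) | COc1ccc(-c2cc(=O)c3c(OCc4ccccc4)c(-c4c(OC)cc(OCc5ccccc5)c(C(C)=O)c4O)c(OCc4ccccc4)cc3o2)cc1 | intermediate
19 | 4-(benzyloxy)benzaldehyde | O=Cc1ccc(OCc2ccccc2)cc1 | starting material
20 | 5,7-bis(benzyloxy)-6-{4-(benzyloxy)-3-[3-(4-(benzyloxy)phenyl)-3-hydroxypropanoyl]-2-hydroxy-6-methoxyphenyl}-2-(4-methoxyphenyl)-4H-chromen-4-one (stereo-undefined) | COc1ccc(-c2cc(=O)c3c(OCc4ccccc4)c(-c4c(OC)cc(OCc5ccccc5)c(C(=O)CC(O)c5ccc(OCc6ccccc6)cc5)c4O)c(OCc4ccccc4)cc3o2)cc1 | intermediate (not isolated)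
21 | 5,7-bis(benzyloxy)-6-{4-(benzyloxy)-3-[(E)-3-(4-(benzyloxy)phenyl)prop-2-enoyl]-2-hydroxy-6-methoxyphenyl}-2-(4-methoxyphenyl)-4H-chromen-4-one (racemic axis) | COc1ccc(-c2cc(=O)c3c(OCc4ccccc4)c(-c4c(OC)cc(OCc5ccccc5)c(C(=O)/C=C/c5ccc(OCc6ccccc6)cc5)c4O)c(OCc4ccccc4)cc3o2)cc1 | intermediate
22 | 5,7-bis(benzyloxy)-6-{5-(benzyloxy)-2-[4-(benzyloxy)phenyl]-7-methoxy-4-oxochroman-8-yl}-2-(4-methoxyphenyl)-4H-chromen-4-one (stereo-undefined) | COc1ccc(-c2cc(=O)c3c(OCc4ccccc4)c(-c4c(OC)cc(OCc5ccccc5)c5c4OC(c4ccc(OCc6ccccc6)cc4)CC5=O)c(OCc4ccccc4)cc3o2)cc1 | intermediate (not isolated)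
23 | 5,7-bis(benzyloxy)-6-{5-(benzyloxy)-2-[4-(benzyloxy)phenyl]-7-methoxy-4-oxo-4H-chromen-8-yl}-2-(4-methoxyphenyl)-4H-chromen-4-one (racemic axis) | COc1ccc(-c2cc(=O)c3c(OCc4ccccc4)c(-c4c(OC)cc(OCc5ccccc5)c5c(=O)cc(-c6ccc(OCc7ccccc7)cc6)oc45)c(OCc4ccccc4)cc3o2)cc1 | intermediate
24 | 5,7-dihydroxy-6-[5-hydroxy-2-(4-hydroxyphenyl)-7-methoxy-4-oxo-4H-chromen-8-yl]-2-(4-methoxyphenyl)-4H-chromen-4-one (4',7''-di-O-methyl ether of 6,8''-biapigenin) | COc1ccc(-c2cc(=O)c3c(O)c(-c4c(OC)cc(O)c5c(=O)cc(-c6ccc(O)cc6)oc45)c(O)cc3o2)cc1 | target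

**Totals and risks**

Total step count: 15. Longest linear sequence: 11 steps (steps 1–6, then 11–15, from compound 1); the branch from 11 contributes steps 7–10.

Three steps most likely to fail:

Step 11 (tetra-ortho-substituted Suzuki coupling) is the most exposed. Boronate 16 can protodeboronate, transmetalation is slow, and the ortho substituent beside boron is a freely rotating OMOM group. The fallback sets out from 13 (with 10 and 19) and comes back at 23. Both flavones are completed first, so that one ortho substituent at the coupling site is the tied-back ring oxygen. Compound 13 is condensed with 19 (KOH, EtOH, rt) through the β-hydroxy ketone F1 to the iodochalcone F2, which is cyclised with I2/DMSO at 130 °C through the flavanone F3 to the 8-iodoflavone F4. Iodide 10 is turned into the flavone 6-boronate F5 (B2pin2, Pd(dppf)Cl2, KOAc, dioxane, 90 °C). Coupling F5 with F4 (Pd(OAc)2, SPhos, K3PO4, toluene/H2O, 100 °C) gives 23 directly.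

Step 13 (key Claisen–Schmidt condensation on the flavone-bearing, hindered ketone) may be slow, and hydroxide can open the pyranone of unit A. The fallback sets out from 18 and comes back at 23. It is a hydroxide-free crossed Claisen condensation. Compound 18 is treated with LiN(SiMe3)2 (3.5 equiv, THF, −78 °C) to give the dilithium phenoxide-enolate F6. This is C-acylated with 4-(benzyloxy)benzoyl chloride (1.1 equiv, −78 °C to rt) to the 1,3-diketone F7. Cyclodehydration with catalytic TsOH in toluene at 80 °C gives 23, so neither chalcone 21 nor an oxidation is needed.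

Step 10 (Miyaura borylation of the di-ortho-oxygenated iodide) may give mainly protodeiodination. The fallback sets out from 15 (with 10) and comes back at 17. Zinc is inserted into the C–I bond of 15 (Zn dust, LiCl, THF, 50 °C; the ketone is tolerated) to give the arylzinc iodide F8. Negishi coupling of F8 with 10 (Pd2(dba)3, RuPhos, THF/NMP, 70 °C) gives 17 without any boron intermediate.

**Further compounds**
F1 | step 11 | 1-[6-(benzyloxy)-2-hydroxy-3-iodo-4-methoxyphenyl]-3-[4-(benzyloxy)phenyl]-3-hydroxypropan-1-one (racemic) | COc1cc(OCc2ccccc2)c(C(=O)CC(O)c2ccc(OCc3ccccc3)cc2)c(O)c1I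
F2 | step 11 | (E)-1-[6-(benzyloxy)-2-hydroxy-3-iodo-4-methoxyphenyl]-3-[4-(benzyloxy)phenyl]prop-2-en-1-one | COc1cc(OCc2ccccc2)c(C(=O)/C=C/c2ccc(OCc3ccccc3)cc2)c(O)c1I
F3 | step 11 | 5-(benzyloxy)-2-[4-(benzyloxy)phenyl]-8-iodo-7-methoxychroman-4-one (racemic) | COc1cc(OCc2ccccc2)c2c(c1I)OC(c1ccc(OCc3ccccc3)cc1)CC2=O
F4 | step 11 | 5-(benzyloxy)-2-[4-(benzyloxy)phenyl]-8-iodo-7-methoxy-4H-chromen-4-one | COc1cc(OCc2ccccc2)c2c(=O)cc(-c3ccc(OCc4ccccc4)cc3)oc2c1I
F5 | step 11 | 5,7-bis(benzyloxy)-2-(4-methoxyphenyl)-6-(4,4,5,5-tetramethyl-1,3,2-dioxaborolan-2-yl)-4H-chromen-4-one | COc1ccc(-c2cc(=O)c3c(OCc4ccccc4)c(B4OC(C)(C)C(C)(C)O4)c(OCc4ccccc4)cc3o2)cc1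
F6 | step 13 | dilithium phenoxide-enolate of 18 | [Li+].[Li+].COc1ccc(-c2cc(=O)c3c(OCc4ccccc4)c(-c4c(OC)cc(OCc5ccccc5)c(C(=C)[O-])c4[O-])c(OCc4ccccc4)cc3o2)cc1
F7 | step 13 | 1-{6-(benzyloxy)-3-[5,7-bis(benzyloxy)-2-(4-methoxyphenyl)-4-oxo-4H-chromen-6-yl]-2-hydroxy-4-methoxyphenyl}-3-[4-(benzyloxy)phenyl]propane-1,3-dione | COc1ccc(-c2cc(=O)c3c(OCc4ccccc4)c(-c4c(OC)cc(OCc5ccccc5)c(C(=O)CC(=O)c5ccc(OCc6ccccc6)cc5)c4O)c(OCc4ccccc4)cc3o2)cc1
F8 | step 10 | [3-acetyl-4-(benzyloxy)-6-methoxy-2-(methoxymethoxy)phenyl]zinc iodide | COCOc1c([Zn]I)c(OC)cc(OCc2ccccc2)c1C(C)=O
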